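## Retrosynthetic overview
1. Target ⇐ fluoride removal of seven silyl groups from the all-trans cyclohexenyl aryl ketone.
2. Cyclohexene ⇐ O-to-C allyl shift of a 2-alkenyl-3,4-dihydro-2H-pyran. That ring is closed by the key bond, C–O (chalcone carbonyl O to the tertiary allyl carbon), in an enantioselective oxa-[4+2] of a 2'-hydroxychalcone with the isopropenyl end of a dienyl stilbene.
3. Chalcone ⇐ water opening of a chromenylium salt, itself closed by a C–O bond (phenol O to ketone C) from two unprotected resorcinol carbonyl compounds.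
4. Dienyl stilbene ⇐ Suzuki coupling (dienyl boronate from an enyne) on a bromostilbene ⇐ Horner–Wadsworth–Emmons olefination.
5. Ring order: pyrylium ring (made, then opened), dihydropyran ring, cyclohexene ring.

Abbreviations: TIPS = triisopropylsilyl; TIPSO = triisopropylsilyloxy; IDPi = imidodiphosphorimidate Brønsted acid built from two 3,3'-diaryl-BINOL units with N-triflyl groups. Ring locants: C1 carries the aroyl group, C2 the stilbene aryl group, C3=C4(CH3), C5 is CH2, and C6 carries the 2,4-dihydroxyphenyl group. The target is (1S,2S,6R), with all three substituents mutually trans.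

Assumption: the sense of induction of the new catalyst system cannot be known in advance, so the (S,S)-acid is written and the equally available (R,R)-acid is used if a test run gives the mirror-image adduct.

## Route

**Step 1**
Reactants: 1 5-bromo-2,4-dimethoxybenzaldehyde; 2 diethyl (3,5-dimethoxybenzyl)phosphonate
Product: 3 (E)-1-bromo-5-[2-(3,5-dimethoxyphenyl)ethenyl]-2,4-dimethoxybenzene
Conditions: KOtBu, THF, 0 °C to rt
Reagents that add atoms: none
Why: Horner–Wadsworth–Emmons olefination of a stabilised benzylic phosphonate anion with an aromatic aldehyde gives the E-stilbene almost exclusively, and the aryl bromide is inert.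

**Step 2**
Reactants: 3 (E)-bromotetramethoxystilbene
Product: 4 4-bromo-6-[(E)-2-(3,5-dihydroxyphenyl)ethenyl]benzene-1,3-diol
Conditions: BBr3 (6 equiv), CH2Cl2, −78 °C to rt; MeOH/H2O quench at 0 °C
Reagents that add atoms: none
Why: Lewis-acid aryl methyl ether cleavage is the standard way to free hydroxystilbenes, and it is done here before any acid-labile diene is present.

**Step 3**
Reactants: 4 bromostilbene tetraol
Product: 5 1-bromo-5-[(E)-2-{3,5-bis(TIPSO)phenyl}ethenyl]-2,4-bis(TIPSO)benzene
Conditions: TIPSCl (5 equiv), imidazole, DMF, rt to 40 °C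
Reagents that add atoms: chlorotri(propan-2-yl)silane (TIPSCl), CC(C)[Si](Cl)(C(C)C)C(C)C
Why: Phenol silylation; TIPS aryl ethers survive aqueous phosphate base and strong-acid catalysis, keep the ring electron-rich, and all leave with fluoride at the end.

**Step 4**
Reactants: 5 tetra-TIPS bromostilbene; 6 2-methylbut-1-en-3-yne; 7 pinacolborane
Product: 9 1-[(E)-3-methylbuta-1,3-dienyl]-5-[(E)-2-{3,5-bis(TIPSO)phenyl}ethenyl]-2,4-bis(TIPSO)benzene, via dienyl boronate 8 (not isolated)
Conditions: 6 (1.5 equiv), 7 (1.2 equiv), Cp2Zr(H)Cl (5 mol %), Et3N (5 mol %), neat, sealed, 60 °C, then excess 6 vented; then 5, Pd(OAc)2 (3 mol %), SPhos (6 mol %), K3PO4, THF–H2O 10:1, 50 °C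
Reagents that add atoms: none
Why: Zirconocene-catalysed syn-hydroboration takes the terminal alkyne in preference to the 1,1-disubstituted alkene, and the Suzuki–Miyaura coupling keeps the E geometry.

**Step 5**
Reactants: 10 2,4-dihydroxybenzaldehyde; 11 1-(2,4-dihydroxyphenyl)ethanone
Product: 13 (E)-1,3-bis(2,4-dihydroxyphenyl)prop-2-en-1-one, via flavylium chloride 12 (not isolated)
Conditions: HCl (g), EtOAc, 0 °C to rt, 48 h, decant; then NaOAc, EtOH–H2O (pH 5–6), 50 °C, dark, 12 h
Reagents that add atoms: water, O; hydrogen chloride, Cl (chloride of 12 only)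
Why: In this Robinson-type acid condensation the aldol product is trapped by C–O ring closure (phenol O onto the protonated ketone C) as an aromatic, insoluble chromenylium salt, which drives a condensation that free polyphenols do not undergo cleanly under base. At pH 5–6 water then adds at C2 and the hemiketal opens and relaxes to the E-chalcone, the most stable member of the flavylium network.

**Step 6**
Reactants: 13 tetrahydroxychalcone
Product: 14 (E)-1-[2-hydroxy-4-(TIPSO)phenyl]-3-[2,4-bis(TIPSO)phenyl]prop-2-en-1-one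
Conditions: TIPSCl (3.3 equiv), imidazole, DMF, 0 °C to rt
Reagents that add atoms: chlorotri(propan-2-yl)silane (TIPSCl), CC(C)[Si](Cl)(C(C)C)C(C)C
Why: Site-selective silylation; the 2'-OH is locked in a hydrogen bond to the carbonyl and stays free, while the other three phenols react. Capping the 2-OH also blocks re-closure to the chromenylium ion under acid.

**Step 7**
Reactants: 14 tris-TIPS 2'-hydroxychalcone (1.2 equiv); 9 tetra-TIPS dienyl stilbene
Product: 16 (1S,2S,6R) hepta-TIPS ketone [2-hydroxy-4-(TIPSO)phenyl]{6-[2,4-bis(TIPSO)phenyl]-2-[5-((E)-2-{3,5-bis(TIPSO)phenyl}ethenyl)-2,4-bis(TIPSO)phenyl]-4-methylcyclohex-3-en-1-yl}methanone, via dihydropyran 15 (not isolated)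
Conditions: (S,S)-IDPi (5 mol %), CH2Cl2, 4 Å molecular sieves, Ar, dark, −20 °C, 24 h, then rt, 12 h; Et3N quench
Reagents that add atoms: none
Why: Proposed new method: the confined strong acid protonates the very electron-rich chalcone, the only basic site, and the excess of 14 buffers the acid so that 9 never meets free acid and there is no uncatalysed background; the resulting hydroxyallyl cation sits in the chiral anion pocket, where the CH2 terminus of the isopropenyl group, the most nucleophilic carbon of 9, adds to one face of the beta carbon and sets C6; the enol oxygen then closes on the tertiary allyl terminus (C–O bond, formal inverse-demand oxa-[4+2]) to give dihydropyran 15, which also collects cations born from the s-trans diene; this tertiary, aryl-conjugated allyl vinyl ether re-ionises under the same acid and the enol carbon closes irreversibly on the benzylic terminus; A(1,3) strain in the enol puts aroyl and C6-aryl trans, and repulsion between the anion-bearing enol and the ortho-TIPSO aryl group favours the exo closure that puts aroyl and C2-aryl trans, giving the all-equatorial and most stable isomer; the closest known reaction types are acid-promoted oxa-Diels–Alder reactions of enones with alkenes, the acid-induced conversion of hetero-Diels–Alder adducts to Diels–Alder adducts (Claisen-type O-to-C shift), confined-acid Diels–Alder reactions of dienones, and the chiral boron-promoted Diels–Alder reaction of 2'-hydroxychalcones.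

**Step 8**
Reactants: 16 hepta-TIPS ketone
Product: 17 target, (2,4-dihydroxyphenyl){(1S,2S,6R)-6-(2,4-dihydroxyphenyl)-2-[5-((E)-2-(3,5-dihydroxyphenyl)ethenyl)-2,4-dihydroxyphenyl]-4-methylcyclohex-3-en-1-yl}methanone
Conditions: TBAF (8 equiv), AcOH (8 equiv), THF, 0 °C to rt, Ar, dark
Reagents that add atoms: none
Why: Buffered fluoride desilylation frees all seven phenols without strong acid or base, so the alkene, the E-stilbene and the C1 centre next to the hydrogen-bonded aryl ketone are left untouched.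

## Compound list
1 | 5-bromo-2,4-dimethoxybenzaldehyde | O=Cc1cc(Br)c(OC)cc1OC | starting material
2 | diethyl (3,5-dimethoxybenzyl)phosphonate | CCOP(=O)(Cc1cc(OC)cc(OC)c1)OCC | starting material
3 | (E)-1-bromo-5-[2-(3,5-dimethoxyphenyl)ethenyl]-2,4-dimethoxybenzene | COc1cc(OC)cc(/C=C/c2cc(Br)c(OC)cc2OC)c1 | intermediate
4 | 4-bromo-6-[(E)-2-(3,5-dihydroxyphenyl)ethenyl]benzene-1,3-diol | Oc1cc(O)cc(/C=C/c2cc(Br)c(O)cc2O)c1 | intermediate
5 | tetra-TIPS ether of 4 | Brc1cc(/C=C/c2cc(O[Si](C(C)C)(C(C)C)C(C)C)cc(O[Si](C(C)C)(C(C)C)C(C)C)c2)c(O[Si](C(C)C)(C(C)C)C(C)C)cc1O[Si](C(C)C)(C(C)C)C(C)C | intermediate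
6 | 2-methylbut-1-en-3-yne | C#CC(C)=C | starting material
7 | pinacolborane | CC1(C)OBOC1(C)C | starting material
8 | (E)-2-(3-methylbuta-1,3-dienyl)-4,4,5,5-tetramethyl-1,3,2-dioxaborolane | CC(=C)/C=C/B1OC(C)(C)C(C)(C)O1 | intermediate (not isolated)
9 | tetra-TIPS (E,E)-dienyl stilbene | CC(=C)/C=C/c1cc(/C=C/c2cc(O[Si](C(C)C)(C(C)C)C(C)C)cc(O[Si](C(C)C)(C(C)C)C(C)C)c2)c(O[Si](C(C)C)(C(C)C)C(C)C)cc1O[Si](C(C)C)(C(C)C)C(C)C | intermediate
10 | 2,4-dihydroxybenzaldehyde | O=Cc1ccc(O)cc1O | starting material
11 | 1-(2,4-dihydroxyphenyl)ethanone | CC(=O)c1ccc(O)cc1O | starting material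
12 | 2-(2,4-dihydroxyphenyl)-7-hydroxychromenylium chloride | [Cl-].Oc1ccc(-c2ccc3ccc(O)cc3[o+]2)c(O)c1 | intermediate (not isolated)
13 | (E)-1,3-bis(2,4-dihydroxyphenyl)prop-2-en-1-one | O=C(/C=C/c1ccc(O)cc1O)c1ccc(O)cc1O | intermediate
14 | (E)-1-[2-hydroxy-4-(TIPSO)phenyl]-3-[2,4-bis(TIPSO)phenyl]prop-2-en-1-one | O=C(/C=C/c1ccc(O[Si](C(C)C)(C(C)C)C(C)C)cc1O[Si](C(C)C)(C(C)C)C(C)C)c1ccc(O[Si](C(C)C)(C(C)C)C(C)C)cc1O | intermediate
15 | (4R)-4-[2,4-bis(TIPSO)phenyl]-6-[2-hydroxy-4-(TIPSO)phenyl]-2-methyl-2-[(E)-2-arylethenyl]-3,4-dihydro-2H-pyran, aryl as in 9, both C2 epimers | CC1(/C=C/c2cc(/C=C/c3cc(O[Si](C(C)C)(C(C)C)C(C)C)cc(O[Si](C(C)C)(C(C)C)C(C)C)c3)c(O[Si](C(C)C)(C(C)C)C(C)C)cc2O[Si](C(C)C)(C(C)C)C(C)C)C[C@@H](c2ccc(O[Si](C(C)C)(C(C)C)C(C)C)cc2O[Si](C(C)C)(C(C)C)C(C)C)C=C(c2ccc(O[Si](C(C)C)(C(C)C)C(C)C)cc2O)O1 | intermediate (not isolated)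
16 | (1S,2S,6R) all-trans hepta-TIPS cyclohexenyl ketone | CC1=C[C@H](c2cc(/C=C/c3cc(O[Si](C(C)C)(C(C)C)C(C)C)cc(O[Si](C(C)C)(C(C)C)C(C)C)c3)c(O[Si](C(C)C)(C(C)C)C(C)C)cc2O[Si](C(C)C)(C(C)C)C(C)C)[C@@H](C(=O)c2ccc(O[Si](C(C)C)(C(C)C)C(C)C)cc2O)[C@H](c2ccc(O[Si](C(C)C)(C(C)C)C(C)C)cc2O[Si](C(C)C)(C(C)C)C(C)C)C1 | intermediate
17 | CNP0327388.1, (1S,2S,6R) all-trans | CC1=C[C@H](c2cc(/C=C/c3cc(O)cc(O)c3)c(O)cc2O)[C@@H](C(=O)c2ccc(O)cc2O)[C@H](c2ccc(O)cc2O)C1 | target

## Step count and risks
Total steps: 8. Longest linear sequence: 6 (steps 1, 2, 3, 4, 7, 8).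

**Step 7 (new method).**
- Risks: a low exo:endo ratio or low ee, arrest at 15, oligomerisation of 9, and catalyst loss if an ortho-silyl group is shed and a chromenylium ion forms.
- Fallback: it sets out from 14 and 9 and returns at 16, using the known chiral boron-promoted Diels–Alder reaction of 2'-hydroxychalcones.
- Procedure: 14 is bound through its free 2'-OH and its carbonyl O to the borate made from VANOL and B(OPh)3 (stoichiometric, CH2Cl2, 4 Å molecular sieves, rt). Then 9 is added.
- Selectivity: this promoter family is known to give the exo, all-trans adduct with 5-styryl-2,4-dioxygenated aryl dienes. The VANOL antipode is chosen for the (1S,2S,6R) series, and aqueous work-up frees 16.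
- It makes no compound outside the list (F0).

**Step 4 (one-pot hydroboration and coupling of a hindered, electron-rich bromide).**
- Risks: slow oxidative addition, protodeboronation of 8, and partial silyl loss.
- Fallback: it sets out from 5 and returns at 9.
- Procedure: a Heck reaction of 5 with 2-methylbut-3-en-2-ol (Pd(OAc)2, P(o-tol)3, Et3N, DMF, 90 °C) gives the tertiary allylic alcohol (E)-4-aryl-2-methylbut-3-en-2-ol F1. Mesylation and elimination (MsCl, Et3N, CH2Cl2, 0 °C to rt) then gives 9.

**Step 5 (chromenylium closure and reopening).**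
- Risks: incomplete relaxation to the E-chalcone, or drift to the flavanone.
- Fallback: it sets out from 10 and 11 and returns at 13 by the classical protected Claisen–Schmidt route.
- Procedure: 10 with MOMCl and iPr2NEt gives 2,4-bis(methoxymethoxy)benzaldehyde F2. 11 with MOMCl and K2CO3 in acetone gives 1-[2-hydroxy-4-(methoxymethoxy)phenyl]ethanone F3.
- KOH in EtOH then joins them to the tris-MOM 2'-hydroxychalcone F4. HCl in MeOH at 40 °C, followed by the same NaOAc buffer, gives 13.

## Further compounds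
F0 | step 7 | none | none
F1 | step 4 | (E)-4-{5-[(E)-2-(3,5-bis(TIPSO)phenyl)ethenyl]-2,4-bis(TIPSO)phenyl}-2-methylbut-3-en-2-ol | CC(C)(O)/C=C/c1cc(/C=C/c2cc(O[Si](C(C)C)(C(C)C)C(C)C)cc(O[Si](C(C)C)(C(C)C)C(C)C)c2)c(O[Si](C(C)C)(C(C)C)C(C)C)cc1O[Si](C(C)C)(C(C)C)C(C)C
F2 | step 5 | 2,4-bis(methoxymethoxy)benzaldehyde | COCOc1ccc(C=O)c(OCOC)c1
F3 | step 5 | 1-[2-hydroxy-4-(methoxymethoxy)phenyl]ethanone | CC(=O)c1ccc(OCOC)cc1O
F4 | step 5 | (E)-1-[2-hydroxy-4-(methoxymethoxy)phenyl]-3-[2,4-bis(methoxymethoxy)phenyl]prop-2-en-1-one | O=C(/C=C/c1ccc(OCOC)cc1OCOC)c1ccc(OCOC)cc1O
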